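Everything rests on cutting the piperidine ring at C4′–C5′. In this ring (N1′, C2′–C6′) all branching and chirality sit on C2′ beside nitrogen, while C3′–C6′ are plain methylenes; ring-closing metathesis therefore forms the six-membered ring and the remote C4′=C5′ bond in one operation with C2′ as a spectator. Its precursor is the methyl carbamate of an (S)-1-arylbut-3-enylamine bearing an allyl group on nitrogen (aryl = 2,6-bis(benzyloxy)-4-(methoxymethoxy)phenyl), C2′ being set beforehand by sulfinyl-imine allylation. The uniquely protected para oxygen later becomes O1, so ring C can only close to the 6-substituted flavanone, whose C2 is set by asymmetric aryl addition to a chromone.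

Key step: step 7

Remark: flavanone labels are O1, C2–C4, C4a, C5–C8, C8a (rings A, B, C) and piperidine labels are N1′, C2′–C6′; the indium-mediated allylation is assumed to take its usual chelated course on the (R)-sulfinyl imine (Si-face attack), which gives S at C2′.

Step 1
Reactants: 1 3,5-bis(benzyloxy)phenol
Product: 3 2,6-bis(benzyloxy)-4-hydroxybenzaldehyde, via aryl iminium chloride 2 (not isolated)
Conditions: POCl3, DMF, MeCN, 0 °C → rt; then H2O, 50 °C
Reagents that add atoms: N,N-dimethylformamide CN(C)C=O; water O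
Why: Vilsmeier–Haack formylation, in which the chloroiminium ion should attack mainly the ring carbon para to the free hydroxyl and between the two benzyloxy groups, as is usual for 3,5-dialkoxyphenols, the hydrogen-bonded ortho-formyl isomer being removed by chromatography or crystallisation.

Step 2
Reactants: 3 2,6-bis(benzyloxy)-4-hydroxybenzaldehyde
Product: 4 2,6-bis(benzyloxy)-4-(methoxymethoxy)benzaldehyde
Conditions: MOMCl, K2CO3, acetone, 0 °C → rt
Reagents that add atoms: chloromethyl methyl ether COCCl
Why: Williamson-type O-alkylation of the acidic para-formyl phenoxide (acetal protection) marks the para oxygen, the later O1, as the only one that is not a benzyl ether.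

Step 3
Reactants: 4 2,6-bis(benzyloxy)-4-(methoxymethoxy)benzaldehyde; 5 (R)-2-methylpropane-2-sulfinamide
Product: 6 (R,E)-N-{[2,6-bis(benzyloxy)-4-(methoxymethoxy)phenyl]methylidene}-2-methylpropane-2-sulfinamide
Conditions: Ti(OEt)4, THF, 65 °C
Reagents that add atoms: none
Why: Lewis acid-mediated condensation of an aldehyde with a sulfinamide, in which Ti(OEt)4 activates the hindered, electron-rich carbonyl group and binds the water, should give the E-configured N-sulfinyl aldimine.

Step 4
Reactants: 6 (R,E)-N-{[2,6-bis(benzyloxy)-4-(methoxymethoxy)phenyl]methylidene}-2-methylpropane-2-sulfinamide; 7 allyl bromide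
Product: 8 (R)-N-{(1S)-1-[2,6-bis(benzyloxy)-4-(methoxymethoxy)phenyl]but-3-en-1-yl}-2-methylpropane-2-sulfinamide
Conditions: In (powder), THF, 60 °C
Reagents that add atoms: none
Why: Barbier-type indium-mediated allylation of an N-tert-butanesulfinyl aldimine should pass through a chair-like six-membered transition state with indium held by the sulfinyl group, so that the allyl group reaches the Si face of the imine carbon and the later C2′ is set S under control of the sulfur stereocentre.

Step 5
Reactants: 8 (R)-N-{(1S)-1-[2,6-bis(benzyloxy)-4-(methoxymethoxy)phenyl]but-3-en-1-yl}-2-methylpropane-2-sulfinamide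
Product: 10 methyl N-{(1S)-1-[2,6-bis(benzyloxy)-4-(methoxymethoxy)phenyl]but-3-en-1-yl}carbamate, via primary amine 9 (not isolated)
Conditions: HCl (4 M in dioxane), MeOH, 0 °C; then NaHCO3 (aq), ClCO2Me, EtOAc, 0 °C → rt
Reagents that add atoms: methyl chloroformate COC(=O)Cl
Why: Acid methanolysis of the N–S bond, expected at 0 °C to be much faster than cleavage of the aryl methoxymethyl ether or ionisation of the benzylic C–N bond, followed by Schotten–Baumann N-acylation gives a methyl carbamate that masks the nitrogen for metathesis and is the precursor of the N-methyl group.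

Step 6
Reactants: 10 methyl N-{(1S)-1-[2,6-bis(benzyloxy)-4-(methoxymethoxy)phenyl]but-3-en-1-yl}carbamate; 7 allyl bromide
Product: 11 methyl N-allyl-N-{(1S)-1-[2,6-bis(benzyloxy)-4-(methoxymethoxy)phenyl]but-3-en-1-yl}carbamate
Conditions: NaH, DMF, 0 °C → rt
Reagents that add atoms: none
Why: N-alkylation of the sodium carbamate with an allylic bromide (SN2) places the second terminal alkene on N1′ without touching the stereocentre.

Step 7
Reactants: 11 methyl N-allyl-N-{(1S)-1-[2,6-bis(benzyloxy)-4-(methoxymethoxy)phenyl]but-3-en-1-yl}carbamate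
Product: 12 methyl (2S)-2-[2,6-bis(benzyloxy)-4-(methoxymethoxy)phenyl]-3,6-dihydropyridine-1(2H)-carboxylate
Conditions: RuCl2(=CHPh)(PCy3)(H2IMes) (second-generation Grubbs catalyst, 5 mol %), CH2Cl2 (0.01 M), 40 °C
Reagents that add atoms: none
Why: Ring-closing olefin metathesis, well known for N-allyl homoallylic carbamates as a route to 1,2,3,6-tetrahydropyridines: the benzylidene complex first swaps its carbene for the terminal carbon of the N-allyl group (the alkene further from the bulky aryl group), and the resulting alkylidene then undergoes [2+2] addition to the C-allyl alkene and cycloreversion of the metallacyclobutane. This joins C4′ to C5′ as a cis double bond and closes the six-membered ring N1′–C2′–C3′–C4′=C5′–C6′ by intramolecular alkylidene transfer between two terminal alkenes, ethene being the only other product. No stereocentre is formed, and C2′, which is not part of either alkene, keeps its S configuration. The one selectivity required is ring closure in preference to intermolecular metathesis; it is secured by the 1,7-relationship of the alkenes, by dilution and loss of ethene, and by the carbamate, which takes away the basicity of N1′ toward ruthenium and whose planar N–C(=O) unit holds the two allyl arms close. The benzyl ethers and the methoxymethyl ether do not interact with the catalyst.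

Step 8
Reactants: 12 methyl (2S)-2-[2,6-bis(benzyloxy)-4-(methoxymethoxy)phenyl]-3,6-dihydropyridine-1(2H)-carboxylate
Product: 13 (2S)-2-[2,6-bis(benzyloxy)-4-(methoxymethoxy)phenyl]-1-methyl-1,2,3,6-tetrahydropyridine
Conditions: LiAlH4, THF, 0 → 65 °C
Reagents that add atoms: none
Why: Hydride reduction of a methyl carbamate to the N-methyl amine (through the formamide and iminium stages) turns the nitrogen mask into the N-CH3 group of the target while the isolated alkene, the ethers and C2′ are untouched.

Step 9
Reactants: 13 (2S)-2-[2,6-bis(benzyloxy)-4-(methoxymethoxy)phenyl]-1-methyl-1,2,3,6-tetrahydropyridine; 14 N-methoxy-N-methylacetamide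
Product: 17 1-{2,4-bis(benzyloxy)-6-hydroxy-3-[(2S)-1-methyl-1,2,3,6-tetrahydropyridin-2-yl]phenyl}ethan-1-one, via aryllithium 15 (not isolated), via methoxymethyl ketone 16 (not isolated)
Conditions: n-BuLi, THF, −78 → 0 °C; 14, −78 °C → rt; then HCl (3 M), MeOH, 40 °C
Reagents that add atoms: none
Why: Directed ortho-metalation at the only kind of free ring position (flanked by the methoxymethoxy and a benzyloxy group), Weinreb ketone synthesis with the aryllithium, and acid-catalysed acetal exchange, applied only once the acetyl group has deactivated the ring, deliver the ortho-hydroxyacetophenone whose free phenol is para to the carbon that bears C2′.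

Step 10
Reactants: 17 1-{2,4-bis(benzyloxy)-6-hydroxy-3-[(2S)-1-methyl-1,2,3,6-tetrahydropyridin-2-yl]phenyl}ethan-1-one
Product: 19 5,7-bis(benzyloxy)-6-[(2S)-1-methyl-1,2,3,6-tetrahydropyridin-2-yl]-4H-chromen-4-one, via enaminone 18 (not isolated)
Conditions: Me2NCH(OMe)2, toluene, 90 °C; then conc. HCl, CH2Cl2, rt
Reagents that add atoms: N,N-dimethylformamide dimethyl acetal COC(OC)N(C)C
Why: Enaminone formation at the acetyl methyl group followed by acid-promoted intramolecular conjugate addition of the phenol and loss of dimethylamine (the enaminone route to chromones) closes ring C, and since the para oxygen is the only free one it can give only the 6-substituted chromone.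

Step 11
Reactants: 19 5,7-bis(benzyloxy)-6-[(2S)-1-methyl-1,2,3,6-tetrahydropyridin-2-yl]-4H-chromen-4-one; 20 4-(benzyloxy)phenylboronic acid
Product: 21 (2S)-5,7-bis(benzyloxy)-2-[4-(benzyloxy)phenyl]-6-[(2S)-1-methyl-1,2,3,6-tetrahydropyridin-2-yl]-2,3-dihydro-4H-chromen-4-one
Conditions: [Rh(OH)(cod)]2 (2.5 mol %), (S)-MeO-F12-BIPHEP [(S)-6,6′-dimethoxy-2,2′-bis{bis(3,4,5-trifluorophenyl)phosphino}-1,1′-biphenyl] (6 mol %), CH2Cl2/H2O, rt → 40 °C
Reagents that add atoms: none
Why: Rhodium-catalysed asymmetric 1,4-addition of an arylboronic acid to a chromone (Hayashi–Miyaura reaction): transmetalation gives an aryl–rhodium species held by the chiral bisphosphine, which should deliver the aryl group to the Re face of C2 and so set C2 as S under catalyst control, the remote C2′ having no say.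

Step 12
Reactants: 21 (2S)-5,7-bis(benzyloxy)-2-[4-(benzyloxy)phenyl]-6-[(2S)-1-methyl-1,2,3,6-tetrahydropyridin-2-yl]-2,3-dihydro-4H-chromen-4-one
Product: 22 (2S)-5,7-dihydroxy-2-(4-hydroxyphenyl)-6-[(2S)-1-methylpiperidin-2-yl]-2,3-dihydro-4H-chromen-4-one
Conditions: H2 (1 atm), Pd/C (10 % Pd on carbon), EtOAc/MeOH, rt
Reagents that add atoms: none
Why: Heterogeneous catalytic hydrogenation cleaves the three benzyl ethers by hydrogenolysis and saturates C4′=C5′ in one neutral operation at room temperature, under which neither C2 nor C2′ should epimerise.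

Compound list
1 | 3,5-bis(benzyloxy)phenol | Oc1cc(OCc2ccccc2)cc(OCc2ccccc2)c1 | starting material
2 | N-{[2,6-bis(benzyloxy)-4-hydroxyphenyl]methylidene}-N-methylmethanaminium chloride | C[N+](C)=Cc1c(OCc2ccccc2)cc(O)cc1OCc1ccccc1.[Cl-] | intermediate (not isolated)
3 | 2,6-bis(benzyloxy)-4-hydroxybenzaldehyde | O=Cc1c(OCc2ccccc2)cc(O)cc1OCc1ccccc1 | intermediate
4 | 2,6-bis(benzyloxy)-4-(methoxymethoxy)benzaldehyde | COCOc1cc(OCc2ccccc2)c(C=O)c(OCc2ccccc2)c1 | intermediate
5 | (R)-2-methylpropane-2-sulfinamide | CC(C)(C)[S@@](=O)N | starting material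
6 | (R,E)-N-{[2,6-bis(benzyloxy)-4-(methoxymethoxy)phenyl]methylidene}-2-methylpropane-2-sulfinamide | CC(C)(C)[S@@](=O)/N=C/c1c(OCc2ccccc2)cc(OCOC)cc1OCc1ccccc1 | intermediate
7 | allyl bromide | C=CCBr | starting material
8 | (R)-N-{(1S)-1-[2,6-bis(benzyloxy)-4-(methoxymethoxy)phenyl]but-3-en-1-yl}-2-methylpropane-2-sulfinamide | CC(C)(C)[S@@](=O)N[C@@H](CC=C)c1c(OCc2ccccc2)cc(OCOC)cc1OCc1ccccc1 | intermediate
9 | (1S)-1-[2,6-bis(benzyloxy)-4-(methoxymethoxy)phenyl]but-3-en-1-amine | N[C@@H](CC=C)c1c(OCc2ccccc2)cc(OCOC)cc1OCc1ccccc1 | intermediate (not isolated)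
10 | methyl N-{(1S)-1-[2,6-bis(benzyloxy)-4-(methoxymethoxy)phenyl]but-3-en-1-yl}carbamate | COC(=O)N[C@@H](CC=C)c1c(OCc2ccccc2)cc(OCOC)cc1OCc1ccccc1 | intermediate
11 | methyl N-allyl-N-{(1S)-1-[2,6-bis(benzyloxy)-4-(methoxymethoxy)phenyl]but-3-en-1-yl}carbamate | COC(=O)N(CC=C)[C@@H](CC=C)c1c(OCc2ccccc2)cc(OCOC)cc1OCc1ccccc1 | intermediate
12 | methyl (2S)-2-[2,6-bis(benzyloxy)-4-(methoxymethoxy)phenyl]-3,6-dihydropyridine-1(2H)-carboxylate | COC(=O)N1CC=CC[C@H]1c1c(OCc2ccccc2)cc(OCOC)cc1OCc1ccccc1 | intermediate
13 | (2S)-2-[2,6-bis(benzyloxy)-4-(methoxymethoxy)phenyl]-1-methyl-1,2,3,6-tetrahydropyridine | CN1CC=CC[C@H]1c1c(OCc2ccccc2)cc(OCOC)cc1OCc1ccccc1 | intermediate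
14 | N-methoxy-N-methylacetamide | CON(C)C(C)=O | starting material
15 | {2,4-bis(benzyloxy)-6-(methoxymethoxy)-3-[(2S)-1-methyl-1,2,3,6-tetrahydropyridin-2-yl]phenyl}lithium | CN1CC=CC[C@H]1c1c(OCc2ccccc2)cc(OCOC)c([Li])c1OCc1ccccc1 | intermediate (not isolated)
16 | 1-{2,4-bis(benzyloxy)-6-(methoxymethoxy)-3-[(2S)-1-methyl-1,2,3,6-tetrahydropyridin-2-yl]phenyl}ethan-1-one | CN1CC=CC[C@H]1c1c(OCc2ccccc2)cc(OCOC)c(C(C)=O)c1OCc1ccccc1 | intermediate (not isolated)
17 | 1-{2,4-bis(benzyloxy)-6-hydroxy-3-[(2S)-1-methyl-1,2,3,6-tetrahydropyridin-2-yl]phenyl}ethan-1-one | CN1CC=CC[C@H]1c1c(OCc2ccccc2)cc(O)c(C(C)=O)c1OCc1ccccc1 | intermediate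
18 | (2E)-1-{2,4-bis(benzyloxy)-6-hydroxy-3-[(2S)-1-methyl-1,2,3,6-tetrahydropyridin-2-yl]phenyl}-3-(dimethylamino)prop-2-en-1-one | CN1CC=CC[C@H]1c1c(OCc2ccccc2)cc(O)c(C(=O)/C=C/N(C)C)c1OCc1ccccc1 | intermediate (not isolated)
19 | 5,7-bis(benzyloxy)-6-[(2S)-1-methyl-1,2,3,6-tetrahydropyridin-2-yl]-4H-chromen-4-one | CN1CC=CC[C@H]1c1c(OCc2ccccc2)cc2occc(=O)c2c1OCc1ccccc1 | intermediate
20 | 4-(benzyloxy)phenylboronic acid | OB(O)c1ccc(OCc2ccccc2)cc1 | starting material
21 | (2S)-5,7-bis(benzyloxy)-2-[4-(benzyloxy)phenyl]-6-[(2S)-1-methyl-1,2,3,6-tetrahydropyridin-2-yl]-2,3-dihydro-4H-chromen-4-one | CN1CC=CC[C@H]1c1c(OCc2ccccc2)cc2c(c1OCc1ccccc1)C(=O)C[C@@H](c1ccc(OCc3ccccc3)cc1)O2 | intermediate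
22 | (2S)-5,7-dihydroxy-2-(4-hydroxyphenyl)-6-[(2S)-1-methylpiperidin-2-yl]-2,3-dihydro-4H-chromen-4-one | CN1CCCC[C@H]1c1c(O)cc2c(c1O)C(=O)C[C@@H](c1ccc(O)cc1)O2 | target

Total step count: 12. Longest linear sequence: 12 steps (1 to 22); the other starting materials (5, 7, 14, 20) enter directly.

Steps most likely to fail

Step 11. The aryl transfer to the electron-rich 5,7-dialkoxychromone may be sluggish, the facial discrimination at C2 may be insufficient, or ring C may open under the basic aqueous conditions. The (S)-ligand is proposed by analogy with the face selection of biaryl bisphosphine–rhodium catalysts on cyclic enones; the (R)-ligand is used if a model chromone shows the opposite sense. The fallback sets out from 17. Claisen–Schmidt condensation with commercial 4-(benzyloxy)benzaldehyde (KOH, EtOH, rt) gives the chalcone (2E)-1-{2,4-bis(benzyloxy)-6-hydroxy-3-[(2S)-1-methyl-1,2,3,6-tetrahydropyridin-2-yl]phenyl}-3-[4-(benzyloxy)phenyl]prop-2-en-1-one F1. Heating with NaOAc in EtOH closes ring C by reversible oxa-Michael addition and should give 21 together with its C2 epimer (2R)-5,7-bis(benzyloxy)-2-[4-(benzyloxy)phenyl]-6-[(2S)-1-methyl-1,2,3,6-tetrahydropyridin-2-yl]-2,3-dihydro-4H-chromen-4-one F2. Because of C2′ the two are diastereomers and are separated by chromatography, the unwanted epimer being returned to the equilibration. The route is rejoined at 21.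

Step 9. The base may deprotonate a benzylic OCH2 group (followed by Wittig rearrangement) instead of the ring, or the hindered aryllithium may enolise 14 instead of adding to it. The fallback sets out from 13. Friedel–Crafts acetylation of the trialkoxybenzene ring with the mixed anhydride made from AcOH and (CF3CO)2O (CH2Cl2, 0 °C → rt, the amine being protonated) places the acetyl group on the same and only available kind of ring carbon and gives 16. The route is rejoined at 16, which is then treated with HCl/MeOH as in step 9; any material that has lost the methoxymethyl group or has been O-acylated converges on 17 in that treatment. New compounds on this way: none F0.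

Step 12. The C4 carbonyl may be over-reduced, the benzylic C2′–N1′ or C2–O1 bond may undergo hydrogenolysis, or the amine may promote epimerisation at C2 once the phenols are free. The fallback sets out from 21. Diimide generated from 2-nitrobenzenesulfonohydrazide and Et3N (CH2Cl2, rt) reduces only C4′=C5′ and gives (2S)-5,7-bis(benzyloxy)-2-[4-(benzyloxy)phenyl]-6-[(2S)-1-methylpiperidin-2-yl]-2,3-dihydro-4H-chromen-4-one F3. BCl3 with pentamethylbenzene as cation scavenger (CH2Cl2, −78 °C) then cleaves the three benzyl ethers without hydrogen, and the route is rejoined at 22.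

Further compounds
F1 | step 11 | (2E)-1-{2,4-bis(benzyloxy)-6-hydroxy-3-[(2S)-1-methyl-1,2,3,6-tetrahydropyridin-2-yl]phenyl}-3-[4-(benzyloxy)phenyl]prop-2-en-1-one | CN1CC=CC[C@H]1c1c(OCc2ccccc2)cc(O)c(C(=O)/C=C/c2ccc(OCc3ccccc3)cc2)c1OCc1ccccc1
F2 | step 11 | (2R)-5,7-bis(benzyloxy)-2-[4-(benzyloxy)phenyl]-6-[(2S)-1-methyl-1,2,3,6-tetrahydropyridin-2-yl]-2,3-dihydro-4H-chromen-4-one | CN1CC=CC[C@H]1c1c(OCc2ccccc2)cc2c(c1OCc1ccccc1)C(=O)C[C@H](c1ccc(OCc3ccccc3)cc1)O2
F0 | step 9 | none | none
F3 | step 12 | (2S)-5,7-bis(benzyloxy)-2-[4-(benzyloxy)phenyl]-6-[(2S)-1-methylpiperidin-2-yl]-2,3-dihydro-4H-chromen-4-one | CN1CCCC[C@H]1c1c(OCc2ccccc2)cc2c(c1OCc1ccccc1)C(=O)C[C@@H](c1ccc(OCc3ccccc3)cc1)O2
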